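**Plan**
1. Numbering used: cyclohexane ring C5–C6–C7–C8–C9–C10; C4(=C3H2)–C15HO on C5; lactone C11(=C13H2)–C12(=O)–O6 on C7 and C6; C14 (acetoxymethyl) and C1=C2 (vinyl) on C10.
2. Retrosynthetic cuts: first C15=O (back to an isopropenyl methyl group), then C11–C12 and C12–O6 (back to a C7 ethynyl group and the C6 hydroxyl), then the ring bonds C5–C6 and C7–C8 in one operation. This leaves fragment A (C8–C9–C10–C5, an aldehyde with a 2-methylprop-1-enyl group) and fragment B (C6–C7, the enol silane of an ynal).
3. Enabling feature: on the cyclohexane ring C8–O and C6–O stand 1,3 across C7 (aldol relation, C7 α to a C6 aldehyde). C6–O is next to C5, which carries the 2-propenyl branch C4(=C3H2) (carbonyl-ene relation). All four substituents on C5–C8 are trans and equatorial.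
4. Forward order: quaternary C10 (fragment A), then the cyclohexane ring by an aldol/carbonyl-ene cascade, then the lactone ring by carbonylation, then the acetates, and the C15 aldehyde last.
5. Stereochemistry: C10 from enzymatic desymmetrisation of a prochiral diol; C8 and C7 from the chiral acid catalyst; C6 and C5 from the chair of the ene closure.

Key step: step 11

Remark: it is assumed that the lipase acetylates the enantiotopic hydroxymethyl group that leads to the (S)-monoacetate; the opposite preference is covered under the fallbacks.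

**Route**

Step 1
Reactants: 1 isobutyraldehyde; 2 diethyl malonate
Product: 3 diethyl 2-(2-methylpropylidene)malonate
Conditions: piperidine (cat.), AcOH (cat.), toluene, reflux, Dean–Stark trap
Reagents that add atoms: none
Why: Knoevenagel condensation of an aldehyde with an active methylene compound, driven by removal of water; no stereocentre is formed.

Step 2
Reactants: 3 diethyl 2-(2-methylpropylidene)malonate; 4 (2-bromoethoxy)(tert-butyl)dimethylsilane
Product: 5 diethyl 2-[2-(tert-butyldimethylsilyloxy)ethyl]-2-(2-methylprop-1-en-1-yl)malonate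
Conditions: NaH, DMF, 0 °C; then 4, NaI (cat.), 50 °C
Reagents that add atoms: none
Why: NaH removes the γ-hydrogen to give the extended enolate, which should be alkylated at the α-carbon (deconjugative alkylation of an alkylidene malonate), so the double bond moves into the side chain as the 2-methylprop-1-enyl group and the future C10 becomes quaternary but not yet stereogenic.

Step 3
Reactants: 5 diethyl 2-[2-(tert-butyldimethylsilyloxy)ethyl]-2-(2-methylprop-1-en-1-yl)malonate
Product: 6 2-[2-(tert-butyldimethylsilyloxy)ethyl]-2-(2-methylprop-1-en-1-yl)propane-1,3-diol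
Conditions: LiAlH4, THF, 0 °C → rt
Reagents that add atoms: none
Why: Hydride reduction of both esters should give the prochiral 2,2-disubstituted propane-1,3-diol; the silyl ether and the trisubstituted alkene are inert.

Step 4
Reactants: 6 2-[2-(tert-butyldimethylsilyloxy)ethyl]-2-(2-methylprop-1-en-1-yl)propane-1,3-diol
Product: 7 (S)-4-(tert-butyldimethylsilyloxy)-2-(hydroxymethyl)-2-(2-methylprop-1-en-1-yl)butyl acetate
Conditions: lipase from Burkholderia cepacia, vinyl acetate, t-BuOMe, rt
Reagents that add atoms: vinyl acetate C=COC(C)=O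
Why: Enzymatic desymmetrisation: a lipase (serine hydrolase class) should acetylate one of the two enantiotopic hydroxymethyl groups irreversibly, which sets the quaternary centre C10 and installs the C14 acetate of the target.

Step 5
Reactants: 7 (S)-4-(tert-butyldimethylsilyloxy)-2-(hydroxymethyl)-2-(2-methylprop-1-en-1-yl)butyl acetate
Product: 8 (R)-4-(tert-butyldimethylsilyloxy)-2-formyl-2-(2-methylprop-1-en-1-yl)butyl acetate
Conditions: Dess–Martin periodinane, NaHCO3, CH2Cl2, 0 °C → rt
Reagents that add atoms: none
Why: Dess–Martin oxidation of the neopentyl alcohol; the aldehyde has no α-hydrogen, so neither epimerisation nor loss of the β-acetate can occur.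

Step 6
Reactants: 8 (R)-4-(tert-butyldimethylsilyloxy)-2-formyl-2-(2-methylprop-1-en-1-yl)butyl acetate
Product: 9 (R)-2-[2-(tert-butyldimethylsilyloxy)ethyl]-2-(2-methylprop-1-en-1-yl)but-3-en-1-yl acetate
Conditions: Ph3PCH3Br, KN(SiMe3)2, THF, −78 → 0 °C
Reagents that add atoms: methyltriphenylphosphonium bromide C[P+](c1ccccc1)(c1ccccc1)c1ccccc1.[Br-]
Why: Wittig methylenation with the non-stabilised ylide should turn the formyl group into the vinyl group on C10; at low temperature the aldehyde reacts far faster than the acetate.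

Step 7
Reactants: 9 (R)-2-[2-(tert-butyldimethylsilyloxy)ethyl]-2-(2-methylprop-1-en-1-yl)but-3-en-1-yl acetate
Product: 10 (R)-2-(2-hydroxyethyl)-2-(2-methylprop-1-en-1-yl)but-3-en-1-yl acetate
Conditions: HF·pyridine, pyridine, THF, 0 °C
Reagents that add atoms: none
Why: Fluoride cleaves the primary silyl ether under buffered conditions that leave the acetate and the acid-sensitive trisubstituted alkene in place.

Step 8
Reactants: 10 (R)-2-(2-hydroxyethyl)-2-(2-methylprop-1-en-1-yl)but-3-en-1-yl acetate
Product: 11 (R)-2-(2-methylprop-1-en-1-yl)-2-(2-oxoethyl)but-3-en-1-yl acetate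
Conditions: Dess–Martin periodinane, NaHCO3, CH2Cl2, 0 °C → rt
Reagents that add atoms: none
Why: Buffered Dess–Martin oxidation should give the C8 aldehyde (fragment A) without touching the alkenes or the acetate; C10 is quaternary and cannot epimerise.

Step 9
Reactants: 12 4-(trimethylsilyl)but-3-yn-1-ol
Product: 13 4-(trimethylsilyl)but-3-ynal
Conditions: Dess–Martin periodinane, NaHCO3, CH2Cl2, 0 °C; used crude
Reagents that add atoms: none
Why: Dess–Martin oxidation under neutral conditions should give the sensitive ynal without isomerisation to the allenal.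

Step 10
Reactants: 13 4-(trimethylsilyl)but-3-ynal
Product: 14 (Z)-tert-butyldimethyl{[4-(trimethylsilyl)but-1-en-3-yn-1-yl]oxy}silane
Conditions: TBSOTf, Et3N, CH2Cl2, −78 °C
Reagents that add atoms: tert-butyldimethylsilyl trifluoromethanesulfonate CC(C)(C)[Si](C)(C)OS(=O)(=O)C(F)(F)F
Why: Soft enolisation and O-silylation of the aldehyde (its propargylic α-hydrogen is acidic) should give the conjugated enol silane (fragment B), expected mainly as the Z isomer.

Step 11
Reactants: 11 (R)-2-(2-methylprop-1-en-1-yl)-2-(2-oxoethyl)but-3-en-1-yl acetate; 14 (Z)-tert-butyldimethyl{[4-(trimethylsilyl)but-1-en-3-yn-1-yl]oxy}silane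
Product: 16 [(1R,2S,3R,4S,5S)-5-(tert-butyldimethylsilyloxy)-1-ethenyl-3-hydroxy-2-(prop-1-en-2-yl)-4-(trimethylsilylethynyl)cyclohexyl]methyl acetate, via silyloxy aldehyde 15 (not isolated)
Conditions: chiral confined imidodiphosphorimidate Brønsted acid (IDPi, 2 mol%), 14 (1.05 equiv), toluene, −78 → −20 °C; aq. NaHCO3
Reagents that add atoms: none
Why: Proposed new method: the acid is silylated by 14 to a silylium ion pair that activates the aldehyde of 11, the enol silane adds through an open transition state inside the chiral anion (Mukaiyama aldol, bond C7–C8) with silyl transfer to O8 to give 15, and once 14 is consumed the Brønsted acid form of the same catalyst activates the new C6 aldehyde for an intramolecular carbonyl-ene reaction with the 2-methylprop-1-enyl group (bond C5–C6), which gives up a methyl hydrogen and leaves the isopropenyl group and a free C6 hydroxyl. The closest known reaction types are the single Mukaiyama aldol addition of aldehyde-derived enol silanes under confined imidodiphosphorimidate catalysis and the acid-catalysed carbonyl-ene cyclisation of citronellal-type aldehydes to isopulegol-type cyclohexanols; joining them in one flask under one catalyst is new. The only ring closed is the cyclohexane, by attack of alkene carbon C5 on the activated carbonyl carbon C6 through a six-membered chair (exo with respect to the carbonyl group). C8 (Re-face attack on the aldehyde) and C7 (syn topicity) should be set by the catalyst, whose enantiomer is chosen for this sense; C6 and C5 should be set by the chair, in which the C8 silyloxy group, the C7 alkynyl group, the forming C6–O bond and the C5 alkene are all equatorial, so the new centres come out all-trans with the acetoxymethyl group of the fixed centre C10 axial. The step needs catalyst control that overrides the remote centre C10, attack by the trisubstituted alkene and not the vinyl group, and ring closure faster than loss of silanol from 15; it relies on the confined anion, on the much higher nucleophilicity of the 2-methylprop-1-enyl group and on the geminal substitution at C10 that holds the two reacting ends together.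

Step 12
Reactants: 16 [(1R,2S,3R,4S,5S)-5-(tert-butyldimethylsilyloxy)-1-ethenyl-3-hydroxy-2-(prop-1-en-2-yl)-4-(trimethylsilylethynyl)cyclohexyl]methyl acetate
Product: 17 [(1R,2S,3R,4S,5S)-5-(tert-butyldimethylsilyloxy)-1-ethenyl-4-ethynyl-3-hydroxy-2-(prop-1-en-2-yl)cyclohexyl]methyl acetate
Conditions: AgNO3 (10 mol%), acetone/H2O, rt
Reagents that add atoms: none
Why: Silver-catalysed protodesilylation of the alkynylsilane (via the silver acetylide) should free the terminal alkyne under neutral conditions that spare the silyl ether and the acetate.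

Step 13
Reactants: 17 [(1R,2S,3R,4S,5S)-5-(tert-butyldimethylsilyloxy)-1-ethenyl-4-ethynyl-3-hydroxy-2-(prop-1-en-2-yl)cyclohexyl]methyl acetate
Product: 18 [(3aS,4S,6R,7S,7aR)-4-(tert-butyldimethylsilyloxy)-6-ethenyl-3-methylidene-2-oxo-7-(prop-1-en-2-yl)octahydro-1-benzofuran-6-yl]methyl acetate
Conditions: PdCl2 (cat.), SnCl2 (cat.), PPh3, CO (7 atm), MeCN, 75 °C
Reagents that add atoms: carbon monoxide [C-]#[O+]
Why: Palladium-catalysed cyclocarbonylation of a homopropargylic alcohol: the alkoxycarbonylpalladium species from O6 and CO should add syn across the alkyne in the exo mode and protonolysis releases the α-methylene-γ-lactone, trans-fused because O6 and C11 are both equatorial, while the silylated O8 cannot compete.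

Step 14
Reactants: 18 [(3aS,4S,6R,7S,7aR)-4-(tert-butyldimethylsilyloxy)-6-ethenyl-3-methylidene-2-oxo-7-(prop-1-en-2-yl)octahydro-1-benzofuran-6-yl]methyl acetate
Product: 19 [(3aR,4S,6R,7S,7aR)-6-ethenyl-4-hydroxy-3-methylidene-2-oxo-7-(prop-1-en-2-yl)octahydro-1-benzofuran-6-yl]methyl acetate
Conditions: HF·pyridine, THF, 0 °C → rt
Reagents that add atoms: none
Why: Fluoride cleavage of the secondary silyl ether under mildly acidic conditions, in which the α-methylene lactone and the acetate are stable.

Step 15
Reactants: 19 [(3aR,4S,6R,7S,7aR)-6-ethenyl-4-hydroxy-3-methylidene-2-oxo-7-(prop-1-en-2-yl)octahydro-1-benzofuran-6-yl]methyl acetate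
Product: 20 [(3aR,4S,6R,7S,7aR)-4-acetoxy-6-ethenyl-3-methylidene-2-oxo-7-(prop-1-en-2-yl)octahydro-1-benzofuran-6-yl]methyl acetate
Conditions: Ac2O, pyridine, DMAP (cat.), CH2Cl2, 0 °C
Reagents that add atoms: acetic anhydride CC(=O)OC(C)=O
Why: DMAP-catalysed acylation of the secondary alcohol should give the C8 acetate with retention of configuration.

Step 16
Reactants: 20 [(3aR,4S,6R,7S,7aR)-4-acetoxy-6-ethenyl-3-methylidene-2-oxo-7-(prop-1-en-2-yl)octahydro-1-benzofuran-6-yl]methyl acetate
Product: 22 [(3aR,4S,6R,7R,7aR)-4-acetoxy-6-ethenyl-3-methylidene-2-oxo-7-(3-oxoprop-1-en-2-yl)octahydro-1-benzofuran-6-yl]methyl acetate, via allylic alcohol 21 (not isolated)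
Conditions: SeO2 (1.5 equiv), 1,4-dioxane, 80 °C
Reagents that add atoms: selenium dioxide O=[Se]=O
Why: Allylic oxidation by SeO2 (ene reaction at the terminal CH2 of the 1,1-disubstituted alkene, [2,3]-shift to the allylic alcohol, then oxidation to the aldehyde) should act on the isopropenyl methyl group, because the vinyl group has no allylic hydrogen, the lactone methylene is electron-poor and C5–H is shielded by the quaternary C10.

**Compound list**
1 | isobutyraldehyde | CC(C)C=O | starting material
2 | diethyl malonate | CCOC(=O)CC(=O)OCC | starting material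
3 | diethyl 2-(2-methylpropylidene)malonate | CCOC(=O)C(=CC(C)C)C(=O)OCC | intermediate
4 | (2-bromoethoxy)(tert-butyl)dimethylsilane | CC(C)(C)[Si](C)(C)OCCBr | starting material
5 | diethyl 2-[2-(tert-butyldimethylsilyloxy)ethyl]-2-(2-methylprop-1-en-1-yl)malonate | CCOC(=O)C(CCO[Si](C)(C)C(C)(C)C)(C=C(C)C)C(=O)OCC | intermediate
6 | 2-[2-(tert-butyldimethylsilyloxy)ethyl]-2-(2-methylprop-1-en-1-yl)propane-1,3-diol | OCC(CO)(CCO[Si](C)(C)C(C)(C)C)C=C(C)C | intermediate
7 | (S)-4-(tert-butyldimethylsilyloxy)-2-(hydroxymethyl)-2-(2-methylprop-1-en-1-yl)butyl acetate | OC[C@](C=C(C)C)(COC(C)=O)CCO[Si](C)(C)C(C)(C)C | intermediate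
8 | (R)-4-(tert-butyldimethylsilyloxy)-2-formyl-2-(2-methylprop-1-en-1-yl)butyl acetate | O=C[C@](C=C(C)C)(COC(C)=O)CCO[Si](C)(C)C(C)(C)C | intermediate
9 | (R)-2-[2-(tert-butyldimethylsilyloxy)ethyl]-2-(2-methylprop-1-en-1-yl)but-3-en-1-yl acetate | C=C[C@](C=C(C)C)(COC(C)=O)CCO[Si](C)(C)C(C)(C)C | intermediate
10 | (R)-2-(2-hydroxyethyl)-2-(2-methylprop-1-en-1-yl)but-3-en-1-yl acetate | C=C[C@](C=C(C)C)(COC(C)=O)CCO | intermediate
11 | (R)-2-(2-methylprop-1-en-1-yl)-2-(2-oxoethyl)but-3-en-1-yl acetate (fragment A) | C=C[C@](C=C(C)C)(COC(C)=O)CC=O | intermediate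
12 | 4-(trimethylsilyl)but-3-yn-1-ol | C[Si](C)(C)C#CCCO | starting material
13 | 4-(trimethylsilyl)but-3-ynal | C[Si](C)(C)C#CCC=O | intermediate
14 | (Z)-tert-butyldimethyl{[4-(trimethylsilyl)but-1-en-3-yn-1-yl]oxy}silane (fragment B) | C[Si](C)(C)C#C/C=C\O[Si](C)(C)C(C)(C)C | intermediate
15 | (2R,3S,5R)-5-(acetoxymethyl)-3-(tert-butyldimethylsilyloxy)-5-ethenyl-7-methyl-2-(trimethylsilylethynyl)oct-6-enal | C=C[C@](C=C(C)C)(COC(C)=O)C[C@H](O[Si](C)(C)C(C)(C)C)[C@@H](C#C[Si](C)(C)C)C=O | intermediate
16 | [(1R,2S,3R,4S,5S)-5-(tert-butyldimethylsilyloxy)-1-ethenyl-3-hydroxy-2-(prop-1-en-2-yl)-4-(trimethylsilylethynyl)cyclohexyl]methyl acetate | C=C[C@]1(COC(C)=O)C[C@H](O[Si](C)(C)C(C)(C)C)[C@@H](C#C[Si](C)(C)C)[C@H](O)[C@H]1C(C)=C | intermediate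
17 | [(1R,2S,3R,4S,5S)-5-(tert-butyldimethylsilyloxy)-1-ethenyl-4-ethynyl-3-hydroxy-2-(prop-1-en-2-yl)cyclohexyl]methyl acetate | C=C[C@]1(COC(C)=O)C[C@H](O[Si](C)(C)C(C)(C)C)[C@@H](C#C)[C@H](O)[C@H]1C(C)=C | intermediate
18 | [(3aS,4S,6R,7S,7aR)-4-(tert-butyldimethylsilyloxy)-6-ethenyl-3-methylidene-2-oxo-7-(prop-1-en-2-yl)octahydro-1-benzofuran-6-yl]methyl acetate | C=C[C@]1(COC(C)=O)C[C@H](O[Si](C)(C)C(C)(C)C)[C@H]2C(=C)C(=O)O[C@@H]2[C@H]1C(C)=C | intermediate
19 | [(3aR,4S,6R,7S,7aR)-6-ethenyl-4-hydroxy-3-methylidene-2-oxo-7-(prop-1-en-2-yl)octahydro-1-benzofuran-6-yl]methyl acetate | C=C[C@]1(COC(C)=O)C[C@H](O)[C@H]2C(=C)C(=O)O[C@@H]2[C@H]1C(C)=C | intermediate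
20 | [(3aR,4S,6R,7S,7aR)-4-acetoxy-6-ethenyl-3-methylidene-2-oxo-7-(prop-1-en-2-yl)octahydro-1-benzofuran-6-yl]methyl acetate | C=C[C@]1(COC(C)=O)C[C@H](OC(C)=O)[C@H]2C(=C)C(=O)O[C@@H]2[C@H]1C(C)=C | intermediate
21 | [(3aR,4S,6R,7S,7aR)-4-acetoxy-6-ethenyl-7-(3-hydroxyprop-1-en-2-yl)-3-methylidene-2-oxooctahydro-1-benzofuran-6-yl]methyl acetate | C=C[C@]1(COC(C)=O)C[C@H](OC(C)=O)[C@H]2C(=C)C(=O)O[C@@H]2[C@H]1C(=C)CO | intermediate
22 | [(3aR,4S,6R,7R,7aR)-4-acetoxy-6-ethenyl-3-methylidene-2-oxo-7-(3-oxoprop-1-en-2-yl)octahydro-1-benzofuran-6-yl]methyl acetate | C=C[C@]1(COC(C)=O)C[C@H](OC(C)=O)[C@H]2C(=C)C(=O)O[C@@H]2[C@H]1C(=C)C=O | target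

**Step count and risks**

Total step count: 16. Longest linear sequence: 14 (steps 1–8 and 11–16).

Most likely to fail:

1. Step 11 (carries the new-method label). The ene event may not follow the aldol event under the same acid, the aldol intermediate may lose silanol to a conjugated enynal before it cyclises, or the catalyst may control the face of the aldehyde poorly against the remote centre C10. The fallback separates the two events and changes the mode of activation, using known reaction types. It sets out from 11: an enamine-catalysed, syn-selective cross-aldol addition of aldehyde 13 (axially chiral binaphthyl amino sulfonamide as the secondary amine catalyst, N-methylpyrrolidone, 0 °C) should give the β-hydroxy aldehyde F1. Silylation (TBSCl, imidazole, DMF) gives 15, now isolated. Me2AlCl (CH2Cl2, −78 °C) then closes the ring by the carbonyl-ene reaction, and the route is rejoined at 16.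

2. Step 4. The lipase may discriminate the two enantiotopic hydroxymethyl groups poorly, or in the opposite sense. The fallback inverts the desymmetrising event from acylation to hydrolysis. It sets out from 6: acetylation of both hydroxyls (Ac2O, pyridine) gives the diacetate F2, and hydrolysis of one enantiotopic acetate by the same lipase or by an esterase chosen by screening for the (S)-product (phosphate buffer, pH 7) should give the monoacetate of the other sense to the acylation, coming back at 7.

3. Step 16. Oxidation may occur at the ring methine C5–H and not at the methyl group, or may stop at the allylic alcohol, or go beyond the aldehyde. The fallback replaces the direct oxidation by halogenation and Kornblum-type oxidation. It sets out from 20: ene-type chlorination of the isopropenyl group (Ca(OCl)2, solid CO2, CH2Cl2/H2O, 0 °C) should give the allylic chloride F3, and treatment with AgBF4 in DMSO followed by Et3N should give the aldehyde, coming back at 22.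

Further compounds
F1 | step 11 | (2R,3S,5R)-5-(acetoxymethyl)-5-ethenyl-3-hydroxy-7-methyl-2-(trimethylsilylethynyl)oct-6-enal | C=C[C@](C=C(C)C)(COC(C)=O)C[C@H](O)[C@@H](C#C[Si](C)(C)C)C=O
F2 | step 4 | 2-[2-(tert-butyldimethylsilyloxy)ethyl]-2-(2-methylprop-1-en-1-yl)propane-1,3-diyl diacetate | CC(=O)OCC(COC(C)=O)(CCO[Si](C)(C)C(C)(C)C)C=C(C)C
F3 | step 16 | [(3aR,4S,6R,7R,7aR)-4-acetoxy-7-(3-chloroprop-1-en-2-yl)-6-ethenyl-3-methylidene-2-oxooctahydro-1-benzofuran-6-yl]methyl acetate | C=C[C@]1(COC(C)=O)C[C@H](OC(C)=O)[C@H]2C(=C)C(=O)O[C@@H]2[C@H]1C(=C)CCl
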